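In a world of one reversible step started from its reagents, the fraction left of a reagent falls until the forward and back rates are equal, and the product-to-reagent ratio, each multiplied by its partner, then stands at a constant. These flasks chain such steps: each exchange takes one incoming ligand from the solution and gives back one leaving ligand.

| setting | epsilon | beta | cedar | larch | alder |
|---|---|---|---|---|---|
| starting complex | 0.061 M | 0.030 M | 0.061 M | 0.061 M | 0.061 M |
| incoming ligand | 0.122 M | 0.122 M | 0.122 M | 0.183 M | 0.0610 M |
| leaving ligand | 0.18 M | 0.122 M | 0.122 M | 0.122 M | 0.122 M |
| remark | run made earlier | run made earlier |  |  |  |
| time |  |  | 12 h | 12 h | 12 h |

- epsilon (time / h: complex with two exchanged / %, complex with three exchanged / %): 0.200: 6, 1; 0.667: 9, 9; 1.00: 16, 12; 1.50: 22, 15; 2.50: 27, 15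
- beta (time / h: complex with two exchanged / %, complex with three exchanged / %): 0.200: 3, 2; 0.333: 6, 5; 0.667: 12, 13; 1.33: 19, 27; 2.50: 29, 35

(scatter of a reading: 1.5 percentage points)

- which of these holds the largest part of the starting complex at the end of cedar (complex with three exchanged / complex with two exchanged / complex with one exchanged / starting complex)
- which of these holds the largest part of the starting complex at the end of larch (complex with three exchanged / complex with two exchanged / complex with one exchanged / starting complex)
- which of these holds the largest part of the starting complex at the end of alder (complex with three exchanged / complex with two exchanged / complex with one exchanged / starting complex)
- complex with two exchanged at the end of cedar, in percent of the starting complex charged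

- no earlier run changes the charge of incoming ligand; that part of a forecast is a guess

The last step turns complex with two exchanged into complex with three exchanged, and both are read directly, so the fraction left of incoming ligand is what must be reckoned. At the last beta reading, 2.50 h, each complex with two exchanged has taken 2 incoming ligands and each complex with three exchanged 3, which by these readings leaves about 59.9% of the incoming charge, less what the unread complex with one exchanged has taken. The charges of the two ligands are equal in beta, so leaving ligand stands at 2 charges minus that fraction. This gives 2.82 as a reading for the exchange quotient, three-exchanged over two-exchanged multiplied by leaving over incoming ligand, which at balance is the equilibrium constant of the last step. Leaving out the ligand taken by the unread complex with one exchanged sets this reading low, scatter apart.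

Cedar also has equal ligand charges, so by this reading its two complexes stand level with 52.3% of incoming ligand left, and with less left complex with two exchanged is ahead. Epsilon, with the same charges of starting complex and incoming ligand but more leaving ligand, had by the same count about 50.5% left at 2.50 h, below that fraction, with the readings of complex with two exchanged still rising. The margin is thin, but this reckoning commits to two-exchanged ahead of three-exchanged in cedar.

The forecast, with the same constant at 3 to 4 or more and judging that “the runs should be near equilibrium”, gave complex with two exchanged for cedar at 40%, complex with two exchanged for larch and complex with one exchanged for alder.

The flasks give complex with two exchanged in cedar at 39.9% and complex with two exchanged in larch, as forecast. Alder gives starting complex at 28.0%, while the forecast's complex with one exchanged stands at 11.1%.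

    starting complex + incoming ligand ⇌ leaving ligand + complex with one exchanged (K = 5.00, k = 0.490 M⁻¹ min⁻¹)
    complex with one exchanged + incoming ligand ⇌ leaving ligand + complex with two exchanged (K = 28.0, k = 0.240 M⁻¹ min⁻¹)
    complex with two exchanged + incoming ligand ⇌ leaving ligand + complex with three exchanged (K = 3.50, k = 0.750 M⁻¹ min⁻¹)
    starting complex ⇌ dormant form (K = 1.10, k = 0.250 min⁻¹)

In cedar the relaxation half-life of the second exchange, 1.06 h, is short against the 12 h allowed, and complex with two exchanged still reads 40.1% after 120 h. The exchange quotient, read as 2.82 in beta, comes to 3.50 at the end of cedar, and in the neighbour flask, cedar with 0.015 M of starting complex, where complex with three exchanged reaches 61.8% against 33.9% of complex with two exchanged, it is 3.50.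

The readings are simulated with constants of no real substance; noise was put on by code.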